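**The pitfall.** A charge of 0.950 equivalents of incoming ligand looks like one exchange per starting complex, but a complex that has reacted once can go on reacting. A quick number for Sunday's and Wednesday's flasks is therefore better got by counting exchanges than by counting complexes.

| setting | larch | ash | cedar | Sunday's | Wednesday's |
|---|---|---|---|---|---|
| starting complex | 0.12 M | 0.12 M | 0.12 M | 0.12 M | 0.12 M |
| incoming ligand | 0.114 M | 0.114 M | 0.057 M | 0.114 M | 0.114 M |
| leaving ligand | 0.12 M | 0.48 M | 0.24 M | 0.240 M | 0.240 M |
| capture agent | 2.4 mM | 2.4 mM | 2.4 mM | 2.40 mM | 2.40 mM |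
| temperature | 78 °C | 94 °C | 78 °C | 80 °C | 90 °C |
| remark | run made earlier | run made earlier | run made earlier |  |  |
| time |  |  |  | 40 h | 40 h |

| run | time / h | complex with three exchanged / % | complex with one exchanged / % | complex with two exchanged / % | starting complex / % | side product / % |
|---|---|---|---|---|---|---|
| larch | 3.00 | 2.0 | 17.7 | 5.5 | 74.9 | 1.9 |
| larch | 5.00 | 2.8 | 19.9 | 6.5 | 64.6 | 5.9 |
| larch | 8.00 | 5.0 | 21.7 | 13.3 | 54.5 | 8.2 |
| larch | 15.0 | 10.3 | 18.8 | 16.8 | 38.9 | 12.9 |
| larch | 25.0 | 10.4 | 18.6 | 17.2 | 31.5 | 18.2 |
| larch | 40.0 | 14.5 | 16.7 | 17.2 | 23.6 | 27.7 |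
| ash | 1.33 | 1.9 | 17.5 | 6.3 | 56.2 | 18.2 |
| ash | 4.00 | 8.9 | 16.0 | 12.6 | 23.0 | 36.5 |
| ash | 8.00 | 14.5 | 13.9 | 12.2 | 9.8 | 47.6 |
| ash | 10.0 | 17.2 | 11.8 | 13.5 | 5.5 | 53.3 |
| ash | 15.0 | 19.7 | 10.4 | 13.0 | 2.4 | 54.7 |
| ash | 20.0 | 19.8 | 9.5 | 10.5 | 1.2 | 54.7 |
| cedar | 3.00 | 0.6 | 10.4 | 0 | 82.9 | 7.5 |
| cedar | 6.00 | 0.7 | 14.6 | 4.5 | 69.1 | 11.5 |
| cedar | 12.0 | 0.9 | 17.6 | 7.9 | 54.3 | 20.1 |
| cedar | 20.0 | 4.3 | 16.6 | 9.6 | 42.2 | 26.5 |
| cedar | 40.0 | 2.7 | 18.6 | 10.1 | 26.6 | 42.9 |

(standard deviation of a reading: 1 percentage point)

1. which of these there is most of at the end, counted by the starting complex in it, Sunday's (complex with three exchanged / complex with two exchanged / side product / complex with one exchanged)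
2. which of these there is most of at the end, counted by the starting complex in it, Wednesday's (complex with three exchanged / complex with two exchanged / side product / complex with one exchanged)
3. how much there is at the end of the one of these that leads, in percent of the starting complex charged: Sunday's
4. how much there is at the end of the one of these that leads, in percent of the starting complex charged: Wednesday's

**The budget.** At 40.0 h in the larch run, the complexes with one, two and three exchanged, each weighted by its exchanges, add up to 94.6 % of the starting complex charged. The charge of incoming ligand allows 95.0 %, so incoming ligand is the limiting reagent there. These complexes together hold 48.4 % of the starting complex, which makes 1.95 exchanges per exchanged complex.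

**The ceiling.** Sunday's and Wednesday's flasks have the larch charges of starting complex and incoming ligand. If they keep that count, the budget reaches a part of the starting complex equal to c(incoming ligand)/c(starting complex) divided by the count. The remainder is the side-product ceiling, 51.4 %. Only late in a run, once the exchanges have used the budget, as in the larch run at 40.0 h with 94.6 % against 95.0 %, is side product the ceiling less the starting complex still present; early on this subtraction does not hold. The ash run, with the same charges, reads 54.7 % at 20.0 h, which is 3.3 percentage points above it, so the ceiling carries that much doubt.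

**The forecast.** It puts side product ahead in both flasks, at 40 % on Sunday's and 47 % on Wednesday's, with “starting complex nearly gone” on Wednesday's. Against the ceiling, those figures imply 11.4 % and 4.40 % of starting complex left.

    starting complex + incoming ligand → leaving ligand + complex with one exchanged (k = 0.0170 M⁻¹ min⁻¹, Ea = 79.0 kJ mol⁻¹)
    complex with one exchanged + incoming ligand → leaving ligand + complex with two exchanged (k = 0.0400 M⁻¹ min⁻¹, Ea = 75.0 kJ mol⁻¹)
    complex with two exchanged + incoming ligand → leaving ligand + complex with three exchanged (k = 0.0340 M⁻¹ min⁻¹, Ea = 93.0 kJ mol⁻¹)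
    complex with one exchanged + capture agent → trapped intermediate (k = 0.0110 M⁻¹ min⁻¹, Ea = 83.0 kJ mol⁻¹)
    leaving ligand + starting complex → side product (k = 0.00180 M⁻¹ min⁻¹, Ea = 97.0 kJ mol⁻¹)
    (constants at 80 °C)

**The flask.** Sunday's gives 40.0 % of side product and Wednesday's 50.7 %, and side product leads in both. At the end of Sunday's, incoming ligand stands at 0.73 % of its charge and starting complex at 12 %, so the ceiling less that starting complex is 39.4 %. Wednesday's has 1.7 % of starting complex left, and the same subtraction gives 49.7 %. At 400 h, Wednesday's side product stands at 52.4 %, with the ceiling at 51.4 %.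

Readings and results were generated by integration with made-up constants.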